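**Retrosynthetic overview**
1. Target 14 comes from its 8-O-benzyl ether 13 by hydrogenolysis in the last step.
2. Ring C is the only ring built: I2/DMSO oxidative cyclisation of 2'-hydroxychalcone 10 gives flavone 13.
3. Chalcone 10 comes from ring A ketone 7 and ring B aldehyde 8 by a Claisen–Schmidt aldol condensation, which forms the future C2–C3 bond.
4. Ketone 7 comes from catechol ketone 6 by chelation-controlled 3-O-benzylation; 6 comes from catechol 5 by C-acetylation at its only ring C–H.
5. Catechol 5 comes from salicylaldehyde 3 by Dakin oxidation; 3 comes from 3,4,5-trimethoxyphenol 1 by ortho-formylation. Rings A and B are bought as benzene rings.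

Assumption: the target has no stereocentre and is achiral, so no enantiocontrol is needed; the only stereo-element on the route is the E double bond of chalcone 10, which disappears in step 6.

**Route**

Step 1
Reactants: 1 3,4,5-trimethoxyphenol
Product: 3 2-hydroxy-4,5,6-trimethoxybenzaldehyde, via salicyl alcohol 2 (not isolated)
Conditions: (CH2O)n, MgCl2, Et3N, MeCN, reflux; then 1 M HCl
Reagents that add atoms: paraformaldehyde (reacts as formaldehyde), C=O
Why: Magnesium-phenoxide-directed ortho-formylation (Casnati–Skattebøl) delivers formaldehyde only ortho to the OH, the two ortho positions of 1 are equivalent, and the salicyl alkoxide is oxidised in situ by hydride transfer to a second formaldehyde.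

Step 2
Reactants: 3 2-hydroxy-4,5,6-trimethoxybenzaldehyde
Product: 5 3,4,5-trimethoxybenzene-1,2-diol, via aryl formate 4 (not isolated)
Conditions: 30% H2O2 (1.1 equiv), NaOH (1.1 equiv), degassed H2O–THF, 0 °C to rt, N2; then dilute HCl
Reagents that add atoms: hydrogen peroxide, OO
Why: Dakin oxidation of an ortho-hydroxybenzaldehyde, in which hydroperoxide adds to the aldehyde, the electron-rich aryl group migrates to oxygen and the resulting formate is saponified in the same pot.

Step 3
Reactants: 5 3,4,5-trimethoxybenzene-1,2-diol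
Product: 6 1-(2,3-dihydroxy-4,5,6-trimethoxyphenyl)ethan-1-one
Conditions: AcOH, BF3·Et2O, 80 °C, N2; then aq. NaOAc
Reagents that add atoms: acetic acid, CC(=O)O
Why: Friedel–Crafts (Nencki-type) C-acylation at the single remaining ring C–H of 5, which is activated by an ortho OH, an ortho OMe and a para OH, so only one regioisomer can form.

Step 4
Reactants: 6 1-(2,3-dihydroxy-4,5,6-trimethoxyphenyl)ethan-1-one
Product: 7 1-[3-(benzyloxy)-2-hydroxy-4,5,6-trimethoxyphenyl]ethan-1-one
Conditions: BnBr (1.05 equiv), K2CO3 (1.1 equiv), acetone, reflux, N2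
Reagents that add atoms: benzyl bromide, BrCc1ccccc1
Why: Williamson etherification under chelation control, since the 2-OH is tied up in a hydrogen bond to the ketone and is poorly nucleophilic with weak base, so one equivalent of BnBr goes to the 3-OH as in the classical partial alkylation of gallacetophenone.

Step 5
Reactants: 7 1-[3-(benzyloxy)-2-hydroxy-4,5,6-trimethoxyphenyl]ethan-1-one; 8 3,4,5-trimethoxybenzaldehyde
Product: 10 (E)-1-[3-(benzyloxy)-2-hydroxy-4,5,6-trimethoxyphenyl]-3-(3,4,5-trimethoxyphenyl)prop-2-en-1-one, via aldol adduct 9 (not isolated)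
Conditions: KOH (10 equiv), EtOH–H2O, rt, 48 h, N2; then cold dilute HCl
Reagents that add atoms: none
Why: Intermolecular Claisen–Schmidt aldol condensation in which the methyl ketone enolate of 7 adds to the non-enolisable aldehyde 8 and the β-hydroxy ketone loses water (E1cB) to the thermodynamically favoured E-enone, erasing the racemic carbinol centre of 9.

Step 6
Reactants: 10 (E)-1-[3-(benzyloxy)-2-hydroxy-4,5,6-trimethoxyphenyl]-3-(3,4,5-trimethoxyphenyl)prop-2-en-1-one
Product: 13 8-(benzyloxy)-5,6,7-trimethoxy-2-(3,4,5-trimethoxyphenyl)-4H-chromen-4-one, via flavanone 11 (not isolated), via 3-iodoflavanone 12 (not isolated)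
Conditions: I2 (10 mol%), DMSO, 130 °C; then aq. Na2S2O3
Reagents that add atoms: none
Why: Iodine–DMSO oxidative cyclisation, in which oxa-Michael closure of ring C gives the flavanone, α-iodination and loss of HI give the flavone, DMSO re-oxidises HI to I2, and the racemic centres of 11 and 12 are erased.

Step 7
Reactants: 13 8-(benzyloxy)-5,6,7-trimethoxy-2-(3,4,5-trimethoxyphenyl)-4H-chromen-4-one
Product: 14 8-hydroxy-5,6,7-trimethoxy-2-(3,4,5-trimethoxyphenyl)-4H-chromen-4-one (8-hydroxy-5,6,7,3',4',5'-hexamethoxyflavone)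
Conditions: H2 (1 atm), 10% Pd/C, EtOAc–MeOH, rt
Reagents that add atoms: none
Why: Catalytic hydrogenolysis of the benzyl aryl ether on palladium frees the 8-OH while the six methyl ethers and the chromone double bond are untouched at 1 atm and room temperature, and the product has no stereocentre.

**Compound list**
1 | 3,4,5-trimethoxyphenol | COc1cc(O)cc(OC)c1OC | starting material
2 | 2-(hydroxymethyl)-3,4,5-trimethoxyphenol (salicyl alcohol, as its magnesium alkoxide, not isolated) | COc1cc(O)c(CO)c(OC)c1OC | intermediate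
3 | 2-hydroxy-4,5,6-trimethoxybenzaldehyde | COc1cc(O)c(C=O)c(OC)c1OC | intermediate
4 | 2-hydroxy-4,5,6-trimethoxyphenyl formate (aryl formate, not isolated) | O=COc1c(O)cc(OC)c(OC)c1OC | intermediate
5 | 3,4,5-trimethoxybenzene-1,2-diol | COc1cc(O)c(O)c(OC)c1OC | intermediate
6 | 1-(2,3-dihydroxy-4,5,6-trimethoxyphenyl)ethan-1-one | CC(=O)c1c(O)c(O)c(OC)c(OC)c1OC | intermediate
7 | 1-[3-(benzyloxy)-2-hydroxy-4,5,6-trimethoxyphenyl]ethan-1-one | CC(=O)c1c(O)c(OCc2ccccc2)c(OC)c(OC)c1OC | intermediate
8 | 3,4,5-trimethoxybenzaldehyde | COc1cc(C=O)cc(OC)c1OC | starting material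
9 | 1-[3-(benzyloxy)-2-hydroxy-4,5,6-trimethoxyphenyl]-3-hydroxy-3-(3,4,5-trimethoxyphenyl)propan-1-one (aldol adduct, racemic, not isolated) | COc1cc(C(O)CC(=O)c2c(O)c(OCc3ccccc3)c(OC)c(OC)c2OC)cc(OC)c1OC | intermediate
10 | (E)-1-[3-(benzyloxy)-2-hydroxy-4,5,6-trimethoxyphenyl]-3-(3,4,5-trimethoxyphenyl)prop-2-en-1-one | COc1cc(/C=C/C(=O)c2c(O)c(OCc3ccccc3)c(OC)c(OC)c2OC)cc(OC)c1OC | intermediate
11 | 8-(benzyloxy)-5,6,7-trimethoxy-2-(3,4,5-trimethoxyphenyl)chroman-4-one (flavanone, racemic, not isolated) | COc1cc(C2CC(=O)c3c(OC)c(OC)c(OC)c(OCc4ccccc4)c3O2)cc(OC)c1OC | intermediate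
12 | 8-(benzyloxy)-3-iodo-5,6,7-trimethoxy-2-(3,4,5-trimethoxyphenyl)chroman-4-one (3-iodoflavanone, racemic, relative configuration not defined, not isolated) | COc1cc(C2Oc3c(OCc4ccccc4)c(OC)c(OC)c(OC)c3C(=O)C2I)cc(OC)c1OC | intermediate
13 | 8-(benzyloxy)-5,6,7-trimethoxy-2-(3,4,5-trimethoxyphenyl)-4H-chromen-4-one | COc1cc(-c2cc(=O)c3c(OC)c(OC)c(OC)c(OCc4ccccc4)c3o2)cc(OC)c1OC | intermediate
14 | 8-hydroxy-5,6,7-trimethoxy-2-(3,4,5-trimethoxyphenyl)-4H-chromen-4-one (achiral) | COc1cc(-c2cc(=O)c3c(OC)c(OC)c(OC)c(O)c3o2)cc(OC)c1OC | target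

**Summary**
Total step count: 7.
Longest linear sequence: 7 steps (1 to 14); aldehyde 8 enters as a purchased fragment in step 5.

**Steps most likely to fail, with fallbacks**

Step 2. Catechol 5 is very electron-rich and may over-oxidise to quinones in alkaline peroxide or in air; the same sensitivity also threatens step 3. The fallback sets out from 1 and comes back at 6, and never handles free 5. Acetylation of 1 with AcOH and BF3·Et2O at 80 °C gives 1-(2-hydroxy-4,5,6-trimethoxyphenyl)ethan-1-one F1. Duff formylation at its single ring C–H (hexamethylenetetramine, CF3CO2H, 90 °C, then aqueous HCl) gives 3-acetyl-2-hydroxy-4,5,6-trimethoxybenzaldehyde F2. Dakin oxidation with H2O2 and NaOH at 0 °C attacks the aldehyde much faster than the hindered, chelated ketone and passes through 3-acetyl-2-hydroxy-4,5,6-trimethoxyphenyl formate F3, which is saponified in the pot to 6. Compound 6 is an acyl-stabilised, chelated catechol and is far less prone to oxidation than 5.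

Step 4. Mono-benzylation may give some 2-O-benzyl isomer or bis-ether; the correct isomer is recognised by its chelated OH signal near 13 ppm in the 1H NMR spectrum. The fallback sets out from 6 (or from the crude mixture of benzylation products) and comes back at 7. Exhaustive benzylation (BnBr 3 equiv, K2CO3 4 equiv, DMF, 70 °C) gives 1-[2,3-bis(benzyloxy)-4,5,6-trimethoxyphenyl]ethan-1-one F4. MgBr2·Et2O in toluene–Et2O at reflux then cleaves only the benzyl ether ortho to the carbonyl through a six-membered magnesium chelate, leaving the 3-O-benzyl group and giving 7 after aqueous work-up.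

Step 6. Traces of HI at 130 °C could demethylate the 5-OMe or debenzylate, and aurone by-products are possible. The fallback sets out from 7 and comes back at 13, replacing the aldol and oxidation sequence by a redox-neutral Claisen route. The dianion of 7 (LiN(SiMe3)2 3.2 equiv, THF, −78 °C) is C-acylated with 3,4,5-trimethoxybenzoyl chloride (1 equiv, −78 °C to rt, then dilute HCl) to give 1-[3-(benzyloxy)-2-hydroxy-4,5,6-trimethoxyphenyl]-3-(3,4,5-trimethoxyphenyl)propane-1,3-dione F5. Cyclodehydration with catalytic p-toluenesulfonic acid in toluene at 80 °C closes ring C and gives 13 with loss of water only.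

**Further compounds**
F1 | step 2 | 1-(2-hydroxy-4,5,6-trimethoxyphenyl)ethan-1-one | CC(=O)c1c(O)cc(OC)c(OC)c1OC
F2 | step 2 | 3-acetyl-2-hydroxy-4,5,6-trimethoxybenzaldehyde | CC(=O)c1c(O)c(C=O)c(OC)c(OC)c1OC
F3 | step 2 | 3-acetyl-2-hydroxy-4,5,6-trimethoxyphenyl formate | CC(=O)c1c(O)c(OC=O)c(OC)c(OC)c1OC
F4 | step 4 | 1-[2,3-bis(benzyloxy)-4,5,6-trimethoxyphenyl]ethan-1-one | CC(=O)c1c(OCc2ccccc2)c(OCc2ccccc2)c(OC)c(OC)c1OC
F5 | step 6 | 1-[3-(benzyloxy)-2-hydroxy-4,5,6-trimethoxyphenyl]-3-(3,4,5-trimethoxyphenyl)propane-1,3-dione | COc1cc(C(=O)CC(=O)c2c(O)c(OCc3ccccc3)c(OC)c(OC)c2OC)cc(OC)c1OC
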